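The route rests on disconnecting the C3–C4 bond of ring A (drimane numbering), between the C3 carbinol and the quaternary gem-dimethyl carbon C4 next to ring-fusion carbon C5. C4 with its two methyl groups is the Markovnikov radical of an isopropenyl group, so ring B with C5 maps onto (S)-carvone. In the key step an iron hydride transfers a hydrogen atom to the isopropenyl group of a monocyclic carvone derivative whose C10 carries a methyl group and an (S)-2-benzoyloxy-3-oxopropyl chain; the tertiary radical closes ring A onto the aldehyde, forming the quaternary C4, the C3 alcohol and the trans-decalin in one operation. Methylenation, hydroboration and Mitsunobu etherification with umbelliferone finish the synthesis.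

Key step: step 5

Remark on numbering: drimane numbering is used for the decalin throughout. Ring A is C1, C2, C3, C4, C5, C10; ring B is C5 to C10; C11 is the OCH2 carbon. Carvone C5 becomes C5, the carvone carbonyl carbon becomes C9, and carvone C6 becomes C10.

Assumption: compound 3 is carried forward as its mixture of C6 epimers, because C6 is planarised again in step 2.

Step 1
Reactants: 1 (S)-(+)-carvone; 2 iodomethane
Product: 3 (5S)-2,6-dimethyl-5-(prop-1-en-2-yl)cyclohex-2-en-1-one (6-methylcarvone, C6 epimers, trans major)
Conditions: LiN(iPr)2, THF, −78 °C; then MeI, −78 to 0 °C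
Reagents that add atoms: iodomethane, CI
Why: Kinetic deprotonation gives the cross-conjugated α'-enolate of the enone, which is C-methylated (enolate alkylation); the new C6 configuration is irrelevant because C6 is enolised again in step 2.

Step 2
Reactants: 3 6-methylcarvone; 4 allyl bromide
Product: 5 (5R,6R)-2,6-dimethyl-5-(prop-1-en-2-yl)-6-(prop-2-en-1-yl)cyclohex-2-en-1-one
Conditions: LiN(iPr)2, THF, −78 to 0 °C; then allyl bromide, DMPU, −78 to 23 °C
Reagents that add atoms: allyl bromide, C=CCBr
Why: Enolate alkylation of the tetrasubstituted α'-enolate should occur on the face anti to the neighbouring isopropenyl group, which sets the quaternary carbon (future C10) with the allyl chain trans and the methyl group cis to the isopropenyl group, as the trans ring fusion requires.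

Step 3
Reactants: 5 allyl methyl carvone
Product: 6 3-[(1R,6R)-1,3-dimethyl-2-oxo-6-(prop-1-en-2-yl)cyclohex-3-en-1-yl]propanal
Conditions: PdCl2(PhCN)2 (cat.), CuCl2·2H2O (cat.), AgNO2 (cat.), O2 (1 atm), t-BuOH/MeNO2, 23 °C
Reagents that add atoms: dioxygen, O=O
Why: The nitrite-modified, aldehyde-selective (anti-Markovnikov) Wacker-type oxidation should act only on the monosubstituted alkene, a reaction type established for hindered allyl groups on quaternary α-carbons of ketones, and should leave the 1,1-disubstituted and trisubstituted alkenes untouched.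

Step 4
Reactants: 6 keto aldehyde; 7 dibenzoyl peroxide
Product: 8 (2S)-3-[(1R,6R)-1,3-dimethyl-2-oxo-6-(prop-1-en-2-yl)cyclohex-3-en-1-yl]-1-oxopropan-2-yl benzoate
Conditions: (S)-2-(triphenylmethyl)pyrrolidine (10 mol%), hydroquinone (10 mol%), THF, 0 °C
Reagents that add atoms: dibenzoyl peroxide, O=C(OOC(=O)c1ccccc1)c1ccccc1
Why: Enamine-catalysed α-benzoyloxylation of the aldehyde, in which the peroxide should attack the E-enamine on the face anti to the trityl group, sets the (S) centre (future C2) under catalyst control, remote from the ring stereocentres.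

Step 5
Reactants: 8 (S)-α-benzoyloxy aldehyde
Product: 9 (2S,3S,4aR,8aR)-3-hydroxy-4,4,7,8a-tetramethyl-8-oxo-1,2,3,4,4a,5,8,8a-octahydronaphthalen-2-yl benzoate
Conditions: Fe(acac)3 (0.5 equiv), PhSiH3, EtOH, 60 °C
Reagents that add atoms: none
Why: An iron hydride formed from Fe(acac)3 and PhSiH3 should transfer a hydrogen atom to the CH2 terminus of the isopropenyl group (Markovnikov metal-hydride HAT), giving the tertiary radical at C4, which adds to the aldehyde carbon C3; the alkoxy radical is then reduced by divalent iron and protonated by ethanol. The closest known reaction type is the iron-hydride HAT-initiated reductive radical cyclisation (and intermolecular coupling) of alkenes with ketones and aldehydes. Ring A closes in the 6-exo-trig mode through a chair transition state fused trans to ring B, which is available because the C10 side chain and the C5 radical arm are trans and both equatorial on ring B. The new C3 stereocentre is controlled by that chair: the C2 benzoate from step 4 sits equatorial and the carbonyl oxygen should take the equatorial site, away from the axial hydrogens at C1 and C5, so the 3-OH should emerge equatorial and trans to the benzoate, while the new quaternary C4 is not a stereocentre and C5 is untouched. The step needs chemoselective HAT to the isopropenyl group over the electron-poor trisubstituted C7=C8 enone alkene and over carbonyl reduction, which the higher HAT reactivity of the 1,1-disubstituted alkene should secure, and it needs the reversible addition to the aldehyde to be drawn forward, which the fast reduction of the alkoxy radical should secure.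

Step 6
Reactants: 9 hydroxy benzoate enone; 10 methyltriphenylphosphonium bromide
Product: 12 (2S,3S,4aS,8aR)-4,4,7,8a-tetramethyl-8-methylidene-1,2,3,4,4a,5,8,8a-octahydronaphthalene-2,3-diol, via diene benzoate 11 (not isolated)
Conditions: Ph3PCH3Br, KOtBu (excess), toluene, 90 °C; then MeOH, K2CO3, 23 °C
Reagents that add atoms: methyltriphenylphosphonium bromide, C[P+](c1ccccc1)(c1ccccc1)c1ccccc1.[Br-]
Why: Wittig methylenation of the hindered C9 enone should give the exocyclic 7,9(11)-diene, and the methoxide formed on adding methanol then cleaves the benzoate by transesterification; no stereocentre is touched.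

Step 7
Reactants: 12 diene diol
Product: 14 (2S,3S,4aS,8R,8aR)-8-(hydroxymethyl)-4,4,7,8a-tetramethyl-1,2,3,4,4a,5,8,8a-octahydronaphthalene-2,3-diol, via alkylborane 13 (not isolated)
Conditions: 9-BBN (4 equiv), THF, 0 to 50 °C; then NaOH, H2O2, 0 to 23 °C
Reagents that add atoms: hydrogen peroxide, OO
Why: Hydroboration–oxidation: 9-BBN should add anti-Markovnikov to the terminal CH2 of the diene only and deliver hydrogen to C9 from the face opposite the axial C10 methyl group, so that C11 becomes equatorial and cis to that methyl group, and the oxidation retains this configuration.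

Step 8
Reactants: 14 triol; 15 umbelliferone (7-hydroxycoumarin)
Product: 16 7-{[(1R,4aS,6S,7S,8aR)-6,7-dihydroxy-2,5,5,8a-tetramethyl-1,4,4a,5,6,7,8,8a-octahydronaphthalen-1-yl]methoxy}-2H-chromen-2-one (CNP0124364.1)
Conditions: PPh3, DIAD, THF, 0 to 23 °C
Reagents that add atoms: umbelliferone, O=c1ccc2ccc(O)cc2o1
Why: Mitsunobu etherification should engage only the primary C11 alcohol, because backside displacement at the equatorial secondary carbinols C2 and C3 would need an axial trajectory, which at C2 is syn to the axial methyl groups at C4 and C10, and the rigid trans-diequatorial diol cannot close to an epoxide.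

Compound list
1 | (S)-(+)-carvone | CC1=CC[C@@H](CC1=O)C(C)=C | starting material
2 | iodomethane | CI | starting material
3 | (5S)-2,6-dimethyl-5-(prop-1-en-2-yl)cyclohex-2-en-1-one (C6 epimers) | CC1=CC[C@H](C(C)=C)C(C)C1=O | intermediate
4 | allyl bromide | C=CCBr | starting material
5 | (5R,6R)-2,6-dimethyl-5-(prop-1-en-2-yl)-6-(prop-2-en-1-yl)cyclohex-2-en-1-one | CC1=CC[C@H](C(C)=C)[C@](CC=C)(C)C1=O | intermediate
6 | 3-[(1R,6R)-1,3-dimethyl-2-oxo-6-(prop-1-en-2-yl)cyclohex-3-en-1-yl]propanal | CC1=CC[C@H](C(C)=C)[C@](CCC=O)(C)C1=O | intermediate
7 | dibenzoyl peroxide | O=C(OOC(=O)c1ccccc1)c1ccccc1 | starting material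
8 | (2S)-3-[(1R,6R)-1,3-dimethyl-2-oxo-6-(prop-1-en-2-yl)cyclohex-3-en-1-yl]-1-oxopropan-2-yl benzoate | CC1=CC[C@H](C(C)=C)[C@](C[C@H](OC(=O)c2ccccc2)C=O)(C)C1=O | intermediate
9 | (2S,3S,4aR,8aR)-3-hydroxy-4,4,7,8a-tetramethyl-8-oxo-1,2,3,4,4a,5,8,8a-octahydronaphthalen-2-yl benzoate | CC1=CC[C@@H]2C(C)(C)[C@H](O)[C@@H](OC(=O)c3ccccc3)C[C@@]2(C)C1=O | intermediate
10 | methyltriphenylphosphonium bromide | C[P+](c1ccccc1)(c1ccccc1)c1ccccc1.[Br-] | starting material
11 | (2S,3S,4aS,8aR)-3-hydroxy-4,4,7,8a-tetramethyl-8-methylidene-1,2,3,4,4a,5,8,8a-octahydronaphthalen-2-yl benzoate | CC1=CC[C@@H]2C(C)(C)[C@H](O)[C@@H](OC(=O)c3ccccc3)C[C@@]2(C)C1=C | intermediate (not isolated)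
12 | (2S,3S,4aS,8aR)-4,4,7,8a-tetramethyl-8-methylidene-1,2,3,4,4a,5,8,8a-octahydronaphthalene-2,3-diol | CC1=CC[C@@H]2C(C)(C)[C@H](O)[C@@H](O)C[C@@]2(C)C1=C | intermediate
13 | C11 adduct of 12 with 9-borabicyclo[3.3.1]nonane (boron on C11; hydroxyl groups drawn free) | CC1=CC[C@@H]2C(C)(C)[C@H](O)[C@@H](O)C[C@@]2(C)[C@@H]1CB1C2CCCC1CCC2 | intermediate (not isolated)
14 | (2S,3S,4aS,8R,8aR)-8-(hydroxymethyl)-4,4,7,8a-tetramethyl-1,2,3,4,4a,5,8,8a-octahydronaphthalene-2,3-diol | CC1=CC[C@@H]2C(C)(C)[C@H](O)[C@@H](O)C[C@@]2(C)[C@@H]1CO | intermediate
15 | umbelliferone (7-hydroxy-2H-chromen-2-one) | O=c1ccc2ccc(O)cc2o1 | starting material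
16 | 7-{[(1R,4aS,6S,7S,8aR)-6,7-dihydroxy-2,5,5,8a-tetramethyl-1,4,4a,5,6,7,8,8a-octahydronaphthalen-1-yl]methoxy}-2H-chromen-2-one | CC1=CC[C@@H]2C(C)(C)[C@H](O)[C@@H](O)C[C@@]2(C)[C@@H]1COc1ccc2ccc(=O)oc2c1 | target

Total step count: 8. Longest linear sequence: 8 steps, from (S)-carvone.

Steps most likely to fail

Step 5 (key step). The addition of the tertiary radical to the aldehyde is reversible and its facial preference rests only on the chair transition state. The carbonyl oxygen may therefore take the axial site to a significant extent, so that 9 is formed together with its C3 epimer; simple reduction of the radical is the accompanying loss. The fallback sets the C3 centre by hydride delivery instead of by the cyclisation. It sets out from compound 9 as obtained in admixture with its C3 epimer. Oxidation of the mixture with Dess–Martin periodinane (CH2Cl2, 23 °C) should converge both alcohols on the 2-benzoyloxy-3-ketone F1. Reduction with NaBH4 (MeOH/CH2Cl2, −78 to −40 °C) should then deliver hydride axially, from the face away from the axial methyl groups at C4 and C10, and spare the more hindered conjugated C9 ketone. This returns the equatorial alcohol, compound 9.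

Step 4. The enamine of 6 may add intramolecularly to the enone carbon C7 (Michael closure to a bicyclo[2.2.2]octanone) in competition with benzoyloxylation, or the oxygenation may proceed with poor selectivity at the future C2. The fallback introduces the C2 oxygen after ring closure under substrate control; it sets out from compound 6 and comes back at compound 12.
- Cyclisation of 6 under the step 5 conditions (Fe(acac)3, PhSiH3, EtOH) should give the 2-deoxy hydroxy enone F2.
- Dess–Martin periodinane should give the 3,9-dione F3.
- The C3 ketone can enolise only toward C2. Its kinetic enolate (KN(SiMe3)2, THF, −78 °C) with 2-(phenylsulfonyl)-3-phenyloxaziridine should give the equatorial 2-hydroxy-3-ketone F4, the oxidant approaching anti to the axial C10 methyl group.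
- NaBH4 (MeOH/CH2Cl2, −78 °C) should give the trans-diequatorial diol enone F5.
- Wittig methylenation (Ph3PCH3Br, KOtBu, toluene, 90 °C) should give compound 12.

Step 8. Displacement at the β-branched C11 carbinol may be slow enough for the activated phosphonium species to be diverted (alkylation of the hydrazide, or tying up of the ring A diol as a cyclic phosphorane), which stalls the etherification. The fallback separates activation from displacement; it sets out from compound 14 and comes back at compound 16. Selective sulfonylation of the only primary hydroxyl (TsCl, pyridine, 0 °C) should give the primary tosylate F6. Heating F6 with umbelliferone and Cs2CO3 in DMF (70 °C) should give compound 16 by SN2 substitution.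

Further compounds
F1 | step 5 | (2S,4aR,8aR)-4,4,7,8a-tetramethyl-3,8-dioxo-1,2,3,4,4a,5,8,8a-octahydronaphthalen-2-yl benzoate (2-benzoyloxy-3-ketone) | CC1=CC[C@@H]2C(C)(C)C(=O)[C@@H](OC(=O)c3ccccc3)C[C@@]2(C)C1=O
F2 | step 4 | 2-deoxy hydroxy enone: compound 9 with CH2 at C2 in place of the benzoate-bearing carbon (3-OH equatorial; either C3 epimer serves) | CC1=CC[C@@H]2C(C)(C)[C@H](O)CC[C@@]2(C)C1=O
F3 | step 4 | 3,9-dione: the C3 ketone of F2 | CC1=CC[C@@H]2C(C)(C)C(=O)CC[C@@]2(C)C1=O
F4 | step 4 | 2-hydroxy-3-ketone: F3 with an equatorial hydroxyl at C2, trans to the C10 methyl group | CC1=CC[C@@H]2C(C)(C)C(=O)[C@@H](O)C[C@@]2(C)C1=O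
F5 | step 4 | diol enone: compound 9 without the benzoyl group (2,3-trans-diequatorial diol, C9 ketone) | CC1=CC[C@@H]2C(C)(C)[C@H](O)[C@@H](O)C[C@@]2(C)C1=O
F6 | step 8 | primary tosylate of 14 (4-methylbenzenesulfonate on the C11 oxygen, ring A diol free) | CC1=CC[C@@H]2C(C)(C)[C@H](O)[C@@H](O)C[C@@]2(C)[C@@H]1COS(=O)(=O)c1ccc(C)cc1
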